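At early times the target runs ahead: at 4.00 min Monday's flask holds 8.8% of target and 1.4% of side product, but at 20.0 min it holds 25.6% and 17.4%.

| setting | Wednesday's | Monday's | south | south-west |
|---|---|---|---|---|
| starting material | 0.020 M | 0.020 M | 0.020 M | 0.020 M |
| second substrate | 0.020 M | 0.020 M | 0.0200 M | 0.0200 M |
| free enzyme | 2 µM | 3 µM | 4.0 µM | 4.0 µM |
| added ligand | 15 µM | 15 µM | 15 µM | 15 µM |
| temperature | 12 °C | 27 °C | 37 °C | 17 °C |
| remark | run made earlier | run made earlier |  |  |
| time |  |  | 12 min | 12 min |

- Wednesday's (time / min: target / %, side product / %, starting material / %): 3.00: 0.9, 0.7, 101.0; 10.0: 3.3, 2.1, 97.1; 20.0: 7.4, 1.4, 92.7; 30.0: 6.2, 2.7, 91.3; 40.0: 7.4, 3.3, 87.2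
- Monday's (time / min: target / %, side product / %, starting material / %): 4.00: 8.8, 1.4, 88.4; 8.00: 15.0, 4.5, 79.3; 12.0: 20.7, 9.4, 70.6; 15.0: 23.1, 11.1, 64.3; 20.0: 25.6, 17.4, 54.7

(scatter of a reading: 1 percentage point)

* the flask with the highest share of target in all that became target or side product ("all alike" if they lie within 1.5 percentage points) (south / south-west / all alike)
* share of target in all that became target or side product, south
* share of target in all that became target or side product, south-west

- what is said of target includes crystals
- crystals is a solid; its amount is given per volume of the solution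
- steps that have been proposed: free enzyme -> unfolded enzyme; starting material + free enzyme <-> first complex; first complex <-> loaded enzyme + first product; second substrate + loaded enzyme <-> second complex; second complex -> free enzyme + target; target + first product -> side product; free enzyme + added ligand <-> idle complex; crystals <-> target

Let M be c(target) + c(side product) as a fraction of the starting material charged. I want the clock out of this, so I divide the rate of side product by the rate of M. Reading Monday's table row against row, c(side product) grows roughly as the square of M, so the share of target, the selectivity, is one minus b times M, with b the side product over M squared. Monday's run reads 1.04 at 12.0 min and 0.941 at 20.0 min, while the last row of Wednesday's run reads 2.88.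

The proposed side step contains no enzyme, so I take b as inverse to the charge of free enzyme. The product of b and that charge reads 5.76 µM in Wednesday's run at 12 °C and 2.82 µM in Monday's run at 27 °C, about half, a ratio of 0.490. Scaling this exponentially in temperature, my side load, the side product over the square of M, is 0.439 for south and, for south-west, 1.14.

M needs a clock. Treating the starting material as first order, the last rows give time constants of 292 min on Wednesday and 33.2 min on Monday. Scaled the same way, with enzyme, they give 7.64 min for south and 80.9 min for south-west. At 12 min, my estimate of M is then 79.2% in south and 13.8% in south-west, so I reckon a share of 65.3% for south and 84.3% for south-west.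

The forecast names south-west, with 66% for south and 82% for south-west, since “it reaches much lower conversion by 12 min”.

The simulation gives south-west, with 54.5% for south and 82.7% for south-west, so my south stands 11 percentage points too high.

    free enzyme → unfolded enzyme (k = 2.31 × 10⁻⁵ s⁻¹, Ea = 282 kJ mol⁻¹)
    starting material + free enzyme ⇌ first complex (K = 39.4 M⁻¹, k = 64600 M⁻¹ s⁻¹, Ea = 30.0 kJ mol⁻¹, ΔH = −21.0 kJ mol⁻¹)
    first complex ⇌ loaded enzyme + first product (K = 0.00666 M, k = 54.7 s⁻¹, Ea = 73.0 kJ mol⁻¹, ΔH = −61.0 kJ mol⁻¹)
    second substrate + loaded enzyme ⇌ second complex (K = 35.0 M⁻¹, k = 77500 M⁻¹ s⁻¹, Ea = 21.0 kJ mol⁻¹, ΔH = 16.0 kJ mol⁻¹)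
    second complex → free enzyme + target (k = 336 s⁻¹, Ea = 67.0 kJ mol⁻¹)
    target + first product → side product (k = 2.45 M⁻¹ s⁻¹, Ea = 37.0 kJ mol⁻¹)
    free enzyme + added ligand ⇌ idle complex, settled at all times (K = 1.91 × 10⁵ M⁻¹, ΔH = −38.0 kJ mol⁻¹)
    crystals ⇌ target, rate k8*(cs8 - [target]) while solid is left; crystals form when [target] > cs8 (solubility = 0.570 mM, k = 0.176 s⁻¹)
    (constants at 37 °C)

The neighbour is south-west left until 50 min, with amounts and temperature held, so I keep b at 1.14. That flask has made 49.2% of target and side product together, so one minus b times M gives 43.9%, and the flask shows 46.4%. It then holds 22.9% of target and 26.4% of side product.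

The earlier runs and the new flask are simulated on assumed constants; the scatter is artificial.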